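**Retrosynthetic overview**
- Butenolide last: Pd/Cu Sonogashira coupling and 5-exo-dig lactonisation of a terminal (E)-enyne with (Z)-3-iodobut-2-enoic acid (C16–C17 bond, then O–C16).
- The (E)-enyne comes from a side-chain alkyne by Zr-catalysed methylalumination and alkynyl coupling; the alkyne comes from a δ-lactone (DIBAL, Ohira–Bestmann), which also frees the C8 tertiary alcohol.
- Key step: Co–H hydrogen-atom-transfer radical–polar crossover cyclisation of an acyclic (S)-carbinol trienoate. Ring A (C4–C5), ring B (C10–C9) and the δ-lactone (C8–O) form in one operation, steered by the C6 carbinol.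
- The trienoate comes from an (E)-enal by catalytic asymmetric propargylation, methylalumination/iodination and Negishi coupling with a zinc homoenolate.
- The enal comes from propargyl alcohol and a pentynyl Grignard reagent. Ring order: A, then B, then δ-lactone (one pot); butenolide at the end.

Assumption: decalin atoms carry labdane numbers (C1–C10; C18 = 4α-CH2O, C19 = 4β-CH3, C17 = 8β-CH3, C20 = 10β-CH3; side chain numbered on from C11), and the zinc reagent 15, the allenylboronate 10, (S)-TRIP and the Ohira–Bestmann reagent are bought.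

**Step 1**
Reactants: 1 (5-chloropent-1-yn-1-yl)trimethylsilane; 2 prop-2-yn-1-ol
Product: 4 2-methylidene-7-(trimethylsilyl)hept-6-yn-1-ol, via Grignard reagent 3 (not isolated)
Conditions: 1, Mg, THF, 50 °C; 2 + EtMgBr (1.0 equiv), THF, 0 °C; combine, CuI (10 mol%), 0 °C to rt; cold 1 M HCl
Reagents that add atoms: none
Why: Copper-catalysed anti-carbomagnesiation of the propargylic alkoxide (Duboudin–Jousseaume reaction) puts the alkyl group on the internal alkyne carbon and gives, after protonolysis, the 2-substituted allylic alcohol carrying C4, C18 and the future C19; no stereocentre is formed.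

**Step 2**
Reactants: 4 2-methylidene-7-(trimethylsilyl)hept-6-yn-1-ol
Product: 5 tert-butyl(dimethyl){[2-methylidene-7-(trimethylsilyl)hept-6-yn-1-yl]oxy}silane
Conditions: TBSCl, imidazole, DMF, rt
Reagents that add atoms: tert-butyldimethylsilyl chloride, CC(C)(C)[Si](C)(C)Cl
Why: Standard silylation of the primary alcohol; the bulky silyl ether later steers the CH2O group into the equatorial C4 position.

**Step 3**
Reactants: 5 tert-butyl(dimethyl){[2-methylidene-7-(trimethylsilyl)hept-6-yn-1-yl]oxy}silane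
Product: 6 tert-butyl(dimethyl)[(2-methylidenehept-6-yn-1-yl)oxy]silane
Conditions: K2CO3 (0.2 equiv), MeOH, rt
Reagents that add atoms: none
Why: Base-catalysed methanolysis cleaves only the alkynyl C–Si bond; the primary TBS ether is stable to K2CO3/MeOH.

**Step 4**
Reactants: 6 tert-butyl(dimethyl)[(2-methylidenehept-6-yn-1-yl)oxy]silane
Product: 8 (2E)-7-({[tert-butyl(dimethyl)silyl]oxy}methyl)-3-methylocta-2,7-dien-1-ol, via alkenylalane 7 (not isolated)
Conditions: Me3Al (2 equiv), Cp2ZrCl2 (25 mol%), CH2Cl2, rt; n-BuLi, THF, −78 °C; (CH2O)n, rt; aq. Rochelle salt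
Reagents that add atoms: trimethylaluminium, C[Al](C)C; paraformaldehyde (as formaldehyde), C=O
Why: Negishi zirconium-catalysed methylalumination adds Me and Al syn across the terminal alkyne (Me to the internal carbon) and the derived alanate attacks formaldehyde with retention, fixing the E-trisubstituted C5=C10 alkene while the alkene and silyl ether are inert.

**Step 5**
Reactants: 8 (2E)-7-({[tert-butyl(dimethyl)silyl]oxy}methyl)-3-methylocta-2,7-dien-1-ol
Product: 9 (2E)-7-({[tert-butyl(dimethyl)silyl]oxy}methyl)-3-methylocta-2,7-dienal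
Conditions: MnO2, CH2Cl2, rt
Reagents that add atoms: none
Why: Allylic oxidation with MnO2 gives the enal without E/Z isomerisation or loss of the silyl ether.

**Step 6**
Reactants: 9 (2E)-7-({[tert-butyl(dimethyl)silyl]oxy}methyl)-3-methylocta-2,7-dienal; 10 4,4,5,5-tetramethyl-2-(propa-1,2-dien-1-yl)-1,3,2-dioxaborolane
Product: 12 (4S,5E)-10-({[tert-butyl(dimethyl)silyl]oxy}methyl)-6-methylundeca-5,10-dien-1-yn-4-ol, via pinacol borate ester 11 (not isolated)
Conditions: (S)-TRIP (5 mol%), 4 Å MS, toluene, −20 °C; aq. work-up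
Reagents that add atoms: none
Why: Chiral phosphoric acid-catalysed propargylation with an allenylboronate (SE2′ allenyl transfer through a six-membered chair transition state) in which the (S)-catalyst directs attack to the Si face of the aldehyde and so sets the (S)-carbinol, the future C6.

**Step 7**
Reactants: 12 (4S,5E)-10-({[tert-butyl(dimethyl)silyl]oxy}methyl)-6-methylundeca-5,10-dien-1-yn-4-ol
Product: 14 (1E,4S,5E)-10-({[tert-butyl(dimethyl)silyl]oxy}methyl)-1-iodo-2,6-dimethylundeca-1,5,10-trien-4-ol, via alkenylalane 13 (not isolated)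
Conditions: Me3Al (3.5 equiv), Cp2ZrCl2 (25 mol%), CH2Cl2, 0 °C to rt; I2, THF, −30 to 0 °C; aq. NaHCO3/Na2S2O3
Reagents that add atoms: trimethylaluminium, C[Al](C)C; iodine, II
Why: Negishi methylalumination of the O-aluminated homopropargylic alkyne is regio- and syn-selective and iodinolysis of the C–Al bond goes with retention, giving the E-vinyl iodide (future C8=C9) without touching C6.

**Step 8**
Reactants: 14 (1E,4S,5E)-10-({[tert-butyl(dimethyl)silyl]oxy}methyl)-1-iodo-2,6-dimethylundeca-1,5,10-trien-4-ol; 15 (3-tert-butoxy-3-oxopropyl)zinc bromide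
Product: 16 tert-butyl (4E,7S,8E)-13-({[tert-butyl(dimethyl)silyl]oxy}methyl)-7-hydroxy-5,9-dimethyltetradeca-4,8,13-trienoate
Conditions: 15 (2.5 equiv), Pd(dppf)Cl2 (5 mol%), THF/NMP, 40 °C
Reagents that add atoms: none
Why: Negishi sp2–sp3 cross-coupling of the vinyl iodide with the zinc homoenolate proceeds with retention of alkene geometry and tolerates the free alcohol, the silyl ether and the tert-butyl ester.

**Step 9**
Reactants: 16 tert-butyl (4E,7S,8E)-13-({[tert-butyl(dimethyl)silyl]oxy}methyl)-7-hydroxy-5,9-dimethyltetradeca-4,8,13-trienoate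
Product: 17 (4R,5R,6S,8R,9R,10S)-18-{[tert-butyl(dimethyl)silyl]oxy}-6α-hydroxy-8α,13-epoxy-14,15,16-trinorlabdan-13-one (trans-decalin with trans-fused δ-lactone)
Conditions: Co(II)–salen (5 mol%), N-fluoro-2,4,6-trimethylpyridinium BF4 (2 equiv), (Me2SiH)2O (1.5 equiv), PhCF3/HFIP, 0 °C, high dilution
Reagents that add atoms: none
Why: Proposed new method: Co–H hydrogen-atom transfer to the only 1,1-disubstituted alkene gives the tertiary C4 radical, which closes ring A 6-endo onto C5 and ring B 6-endo onto C9 through a chair–chair transition state in which the C6 hydroxyl sits equatorial (axial would be syn-diaxial to C19 and C20), the two E-alkenes give the trans ring fusion and the equatorial C9 chain, the larger CH2OTBS takes the equatorial C4 site, and the C8 radical is oxidised by cobalt to the cation and trapped on its equatorial α-face by the ester carbonyl with loss of isobutene to give the trans-fused lactone; the closest known reactions are Co-salen HAT-initiated radical–polar crossover bicyclisations of oxygenated polyenes (arene-terminated), Co-salen/N-fluoropyridinium hydroacyloxylation of alkenes, and Ti(III) epoxypolyene radical cyclisations of the same topology.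

**Step 10**
Reactants: 17 (4R,5R,6S,8R,9R,10S)-18-{[tert-butyl(dimethyl)silyl]oxy}-6α-hydroxy-8α,13-epoxy-14,15,16-trinorlabdan-13-one
Product: 19 (4R,5R,6S,8R,9R,10S)-9-(but-3-yn-1-yl)-4α-({[tert-butyl(dimethyl)silyl]oxy}methyl)-4β,8β,10β-trimethyl-trans-decalin-6α,8α-diol, via lactol 18 (not isolated)
Conditions: DIBAL-H (2.5 equiv), CH2Cl2, −78 °C; MeOH; then K2CO3 (2 equiv), dimethyl (1-diazo-2-oxopropyl)phosphonate, MeOH/THF, 0 °C to rt
Reagents that add atoms: dimethyl (1-diazo-2-oxopropyl)phosphonate, COP(=O)(OC)C(=[N+]=[N-])C(C)=O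
Why: DIBAL-H stops at the lactol at −78 °C and its open hydroxy-aldehyde form undergoes Seyferth–Gilbert homologation with the Ohira–Bestmann reagent (one-pot ester-to-alkyne protocol), which frees the C8 tertiary alcohol and adds C14 without touching any stereocentre.

**Step 11**
Reactants: 19 (4R,5R,6S,8R,9R,10S)-9-(but-3-yn-1-yl)-4α-({[tert-butyl(dimethyl)silyl]oxy}methyl)-4β,8β,10β-trimethyl-trans-decalin-6α,8α-diol
Product: 21 (4R,5R,6S,8R,9R,10S)-4α-({[tert-butyl(dimethyl)silyl]oxy}methyl)-4β,8β,10β-trimethyl-9-[(3E)-3-methyl-6-(trimethylsilyl)hex-3-en-5-yn-1-yl]-trans-decalin-6α,8α-diol, via O-aluminated alkenylalane 20 (not isolated)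
Conditions: Me3Al (6 equiv), Cp2ZrCl2 (30 mol%), (CH2Cl)2, rt; then Pd(PPh3)4 (5 mol%), ZnCl2 (20 mol%), BrC≡CSiMe3, THF, rt; aq. NaHCO3/Rochelle salt
Reagents that add atoms: trimethylaluminium, C[Al](C)C; (bromoethynyl)trimethylsilane, C[Si](C)(C)C#CBr
Why: Zirconium-catalysed syn-methylalumination of the terminal alkyne (alcohols masked in situ as aluminium alkoxides) followed by Pd/Zn-mediated Negishi coupling of the alkenylalane with the 1-bromoalkyne, both with retention, gives the 13E enyne.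

**Step 12**
Reactants: 21 (4R,5R,6S,8R,9R,10S)-4α-({[tert-butyl(dimethyl)silyl]oxy}methyl)-4β,8β,10β-trimethyl-9-[(3E)-3-methyl-6-(trimethylsilyl)hex-3-en-5-yn-1-yl]-trans-decalin-6α,8α-diol
Product: 22 (4R,5R,6S,8R,9R,10S)-4α-(hydroxymethyl)-4β,8β,10β-trimethyl-9-[(3E)-3-methylhex-3-en-5-yn-1-yl]-trans-decalin-6α,8α-diol
Conditions: TBAF (3 equiv), THF, 0 °C to rt
Reagents that add atoms: none
Why: Fluoride cleaves the alkynyl C–Si and the primary O–Si bonds in one desilylation; no stereocentre or alkene is affected.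

**Step 13**
Reactants: 23 but-2-ynoic acid
Product: 24 (2Z)-3-iodobut-2-enoic acid
Conditions: NaI, AcOH, 110 °C
Reagents that add atoms: sodium iodide, [Na+].[I-]
Why: Anti-hydroiodination of the ynoic acid gives the (Z)-β-iodo acid with iodide and carboxyl cis, as needed for the later lactonisation.

**Step 14**
Reactants: 22 (4R,5R,6S,8R,9R,10S)-4α-(hydroxymethyl)-4β,8β,10β-trimethyl-9-[(3E)-3-methylhex-3-en-5-yn-1-yl]-trans-decalin-6α,8α-diol; 24 (2Z)-3-iodobut-2-enoic acid
Product: 26 (5Z)-5-{(2E)-5-[(4R,5R,6S,8R,9R,10S)-6α,8α-dihydroxy-4α-(hydroxymethyl)-4β,8β,10β-trimethyl-trans-decalin-9-yl]-3-methylpent-2-en-1-ylidene}-4-methylfuran-2(5H)-one (CNP0126806.1), via dienynoic acid 25 (not isolated)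
Conditions: PdCl2(PPh3)2 (5 mol%), CuI (10 mol%), Et3N, MeCN, rt
Reagents that add atoms: none
Why: Tandem Sonogashira coupling and 5-exo-dig lactonisation (Negishi-type ylidenebutenolide synthesis) in which anti-oxymetalation of the (Z)-enynoic acid and protodemetalation place the side chain cis to the ring oxygen, giving the (Z)-alkylidene butenolide with the 13E alkene retained.

**Compound list**
1 | (5-chloropent-1-yn-1-yl)trimethylsilane | C[Si](C)(C)C#CCCCCl | starting material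
2 | prop-2-yn-1-ol | OCC#C | starting material
3 | [5-(trimethylsilyl)pent-4-yn-1-yl]magnesium chloride | C[Si](C)(C)C#CCCC[Mg]Cl | intermediate
4 | 2-methylidene-7-(trimethylsilyl)hept-6-yn-1-ol | C=C(CO)CCCC#C[Si](C)(C)C | intermediate
5 | tert-butyl(dimethyl){[2-methylidene-7-(trimethylsilyl)hept-6-yn-1-yl]oxy}silane | C=C(CO[Si](C)(C)C(C)(C)C)CCCC#C[Si](C)(C)C | intermediate
6 | tert-butyl(dimethyl)[(2-methylidenehept-6-yn-1-yl)oxy]silane | C=C(CO[Si](C)(C)C(C)(C)C)CCCC#C | intermediate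
7 | [(1E)-7-({[tert-butyl(dimethyl)silyl]oxy}methyl)-2-methylocta-1,7-dien-1-yl]dimethylalumane | C[Al](C)/C=C(\C)CCCC(=C)CO[Si](C)(C)C(C)(C)C | intermediate
8 | (2E)-7-({[tert-butyl(dimethyl)silyl]oxy}methyl)-3-methylocta-2,7-dien-1-ol | OC/C=C(\C)CCCC(=C)CO[Si](C)(C)C(C)(C)C | intermediate
9 | (2E)-7-({[tert-butyl(dimethyl)silyl]oxy}methyl)-3-methylocta-2,7-dienal | O=C/C=C(\C)CCCC(=C)CO[Si](C)(C)C(C)(C)C | intermediate
10 | 4,4,5,5-tetramethyl-2-(propa-1,2-dien-1-yl)-1,3,2-dioxaborolane | C=C=CB1OC(C)(C)C(C)(C)O1 | starting material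
11 | O-(pinacolboryl) ether of 12 | C#CC[C@H](OB1OC(C)(C)C(C)(C)O1)/C=C(\C)CCCC(=C)CO[Si](C)(C)C(C)(C)C | intermediate
12 | (4S,5E)-10-({[tert-butyl(dimethyl)silyl]oxy}methyl)-6-methylundeca-5,10-dien-1-yn-4-ol | C#CC[C@H](O)/C=C(\C)CCCC(=C)CO[Si](C)(C)C(C)(C)C | intermediate
13 | (1E)-alkenyl(dimethyl)alane of 12 with the alcohol as OAlMe2 | C[Al](C)/C=C(\C)C[C@H](O[Al](C)C)/C=C(\C)CCCC(=C)CO[Si](C)(C)C(C)(C)C | intermediate
14 | (1E,4S,5E)-10-({[tert-butyl(dimethyl)silyl]oxy}methyl)-1-iodo-2,6-dimethylundeca-1,5,10-trien-4-ol | I/C=C(\C)C[C@H](O)/C=C(\C)CCCC(=C)CO[Si](C)(C)C(C)(C)C | intermediate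
15 | (3-tert-butoxy-3-oxopropyl)zinc bromide | CC(C)(C)OC(=O)CC[Zn]Br | starting material
16 | tert-butyl (4E,7S,8E)-13-({[tert-butyl(dimethyl)silyl]oxy}methyl)-7-hydroxy-5,9-dimethyltetradeca-4,8,13-trienoate | CC(C)(C)OC(=O)CC/C=C(\C)C[C@H](O)/C=C(\C)CCCC(=C)CO[Si](C)(C)C(C)(C)C | intermediate
17 | (4R,5R,6S,8R,9R,10S)-18-{[tert-butyl(dimethyl)silyl]oxy}-6α-hydroxy-8α,13-epoxy-14,15,16-trinorlabdan-13-one | O=C1CC[C@@H]2[C@@]3(C)CCC[C@@](C)(CO[Si](C)(C)C(C)(C)C)[C@@H]3[C@@H](O)C[C@@]2(C)O1 | intermediate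
18 | lactol of 17 (13-ol, both epimers) | OC1CC[C@@H]2[C@@]3(C)CCC[C@@](C)(CO[Si](C)(C)C(C)(C)C)[C@@H]3[C@@H](O)C[C@@]2(C)O1 | intermediate
19 | (4R,5R,6S,8R,9R,10S)-9-(but-3-yn-1-yl)-4α-({[tert-butyl(dimethyl)silyl]oxy}methyl)-4β,8β,10β-trimethyl-trans-decalin-6α,8α-diol | C#CCC[C@@H]1[C@@]2(C)CCC[C@@](C)(CO[Si](C)(C)C(C)(C)C)[C@@H]2[C@@H](O)C[C@@]1(C)O | intermediate
20 | (1E)-alkenyl(dimethyl)alane of 19 with both alcohols as OAlMe2 | C[Al](C)/C=C(\C)CC[C@@H]1[C@@]2(C)CCC[C@@](C)(CO[Si](C)(C)C(C)(C)C)[C@@H]2[C@@H](O[Al](C)C)C[C@@]1(C)O[Al](C)C | intermediate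
21 | (4R,5R,6S,8R,9R,10S)-4α-({[tert-butyl(dimethyl)silyl]oxy}methyl)-4β,8β,10β-trimethyl-9-[(3E)-3-methyl-6-(trimethylsilyl)hex-3-en-5-yn-1-yl]-trans-decalin-6α,8α-diol | C[Si](C)(C)C#C/C=C(\C)CC[C@@H]1[C@@]2(C)CCC[C@@](C)(CO[Si](C)(C)C(C)(C)C)[C@@H]2[C@@H](O)C[C@@]1(C)O | intermediate
22 | (4R,5R,6S,8R,9R,10S)-4α-(hydroxymethyl)-4β,8β,10β-trimethyl-9-[(3E)-3-methylhex-3-en-5-yn-1-yl]-trans-decalin-6α,8α-diol | C#C/C=C(\C)CC[C@@H]1[C@@]2(C)CCC[C@@](C)(CO)[C@@H]2[C@@H](O)C[C@@]1(C)O | intermediate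
23 | but-2-ynoic acid | CC#CC(=O)O | starting material
24 | (2Z)-3-iodobut-2-enoic acid | C/C(I)=C/C(=O)O | intermediate
25 | (2Z,6E)-9-[(4R,5R,6S,8R,9R,10S)-6α,8α-dihydroxy-4α-(hydroxymethyl)-4β,8β,10β-trimethyl-trans-decalin-9-yl]-3,7-dimethylnona-2,6-dien-4-ynoic acid | OC(=O)/C=C(/C)C#C/C=C(\C)CC[C@@H]1[C@@]2(C)CCC[C@@](C)(CO)[C@@H]2[C@@H](O)C[C@@]1(C)O | intermediate
26 | (5Z)-5-{(2E)-5-[(4R,5R,6S,8R,9R,10S)-6α,8α-dihydroxy-4α-(hydroxymethyl)-4β,8β,10β-trimethyl-trans-decalin-9-yl]-3-methylpent-2-en-1-ylidene}-4-methylfuran-2(5H)-one | CC1=CC(=O)O/C1=C\C=C(/C)CC[C@@H]1[C@@]2(C)CCC[C@@](C)(CO)[C@@H]2[C@@H](O)C[C@@]1(C)O | target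

**Step count and risks**
Total steps: 14. Longest linear sequence: 13 (steps 1–12, then 14); step 13 is a one-step side branch.

The three steps most likely to fail:

1. Step 9 (radical–polar crossover bicyclisation/lactonisation). Risks are premature oxidation or hydrogen-atom transfer at the other alkenes, elimination instead of lactone capture, and imperfect equatorial/axial selection at C4. Fallback, from 16 back to 17, replaces the radical initiation by a cationic epoxide-initiated cascade. Mukaiyama hydration of the 1,1-disubstituted alkene of 16 (Mn(dpm)3, PhSiH3, O2, i-PrOH, 0 °C) gives tert-butyl (4E,7S,8E)-14-{[tert-butyl(dimethyl)silyl]oxy}-7,13-dihydroxy-5,9,13-trimethyltetradeca-4,8-dienoate F1 as both C13 epimers. TBAF gives tert-butyl (4E,7S,8E)-7,13,14-trihydroxy-5,9,13-trimethyltetradeca-4,8-dienoate F2. Cyclodehydration of its 1,2-diol (PPh3, DIAD) gives tert-butyl (4E,7S,8E)-7-hydroxy-5,9-dimethyl-12-(2-methyloxiran-2-yl)dodeca-4,8-dienoate F3. MeAlCl2 (CH2Cl2, −78 °C) opens the epoxide at its tertiary carbon and drives the same chair–chair cascade, ended by the tert-butyl ester, to (4R,5R,6S,8R,9R,10S)-6α,18-dihydroxy-8α,13-epoxy-14,15,16-trinorlabdan-13-one F4; the epoxide epimer that cannot place CH2O equatorial gives the 4-epimer, which is removed by chromatography. TBSCl/imidazole on the primary alcohol returns 17.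

2. Step 11 (one-pot methylalumination and alkynyl coupling on an unprotected diol). Fallback, from 17 back to 21, builds the trisubstituted alkene by olefination instead of carbometalation. MeLi (2.2 equiv, THF, −78 °C) opens the lactone to (4R,5R,6S,8R,9R,10S)-18-{[tert-butyl(dimethyl)silyl]oxy}-6α,8α-dihydroxy-14,15-dinorlabdan-13-one F5, a hydroxy methyl ketone in equilibrium with its hemiketal. Horner–Wadsworth–Emmons reaction with diethyl [3-(trimethylsilyl)prop-2-yn-1-yl]phosphonate/LiHMDS gives 21 together with its 13Z isomer, separated by chromatography.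

3. Step 14 (tandem coupling/lactonisation on the free triol; 6-endo pyranone formation and polyene sensitivity are the risks). Fallback, from 22 back to 25, separates coupling from ring closure and closes the ring with silver. 24 is methylated (TMSCHN2) to methyl (2Z)-3-iodobut-2-enoate F6. Sonogashira coupling of 22 with F6 (Pd(PPh3)4, CuI, i-Pr2NH) gives methyl (2Z,6E)-9-[(4R,5R,6S,8R,9R,10S)-6α,8α-dihydroxy-4α-(hydroxymethyl)-4β,8β,10β-trimethyl-trans-decalin-9-yl]-3,7-dimethylnona-2,6-dien-4-ynoate F7, which cannot cyclise. LiOH gives acid 25, now isolated, and AgNO3 (10 mol%, acetone, rt) effects the 5-exo-dig cycloisomerisation to 26.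

**Further compounds**
F1 | step 9 | tert-butyl (4E,7S,8E)-14-{[tert-butyl(dimethyl)silyl]oxy}-7,13-dihydroxy-5,9,13-trimethyltetradeca-4,8-dienoate | CC(C)(C)OC(=O)CC/C=C(\C)C[C@H](O)/C=C(\C)CCCC(C)(O)CO[Si](C)(C)C(C)(C)C
F2 | step 9 | tert-butyl (4E,7S,8E)-7,13,14-trihydroxy-5,9,13-trimethyltetradeca-4,8-dienoate | CC(C)(C)OC(=O)CC/C=C(\C)C[C@H](O)/C=C(\C)CCCC(C)(O)CO
F3 | step 9 | tert-butyl (4E,7S,8E)-7-hydroxy-5,9-dimethyl-12-(2-methyloxiran-2-yl)dodeca-4,8-dienoate | CC(C)(C)OC(=O)CC/C=C(\C)C[C@H](O)/C=C(\C)CCCC1(C)CO1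
F4 | step 9 | (4R,5R,6S,8R,9R,10S)-6α,18-dihydroxy-8α,13-epoxy-14,15,16-trinorlabdan-13-one | O=C1CC[C@@H]2[C@@]3(C)CCC[C@@](C)(CO)[C@@H]3[C@@H](O)C[C@@]2(C)O1
F5 | step 11 | (4R,5R,6S,8R,9R,10S)-18-{[tert-butyl(dimethyl)silyl]oxy}-6α,8α-dihydroxy-14,15-dinorlabdan-13-one | CC(=O)CC[C@@H]1[C@@]2(C)CCC[C@@](C)(CO[Si](C)(C)C(C)(C)C)[C@@H]2[C@@H](O)C[C@@]1(C)O
F6 | step 14 | methyl (2Z)-3-iodobut-2-enoate | COC(=O)/C=C(/C)I
F7 | step 14 | methyl (2Z,6E)-9-[(4R,5R,6S,8R,9R,10S)-6α,8α-dihydroxy-4α-(hydroxymethyl)-4β,8β,10β-trimethyl-trans-decalin-9-yl]-3,7-dimethylnona-2,6-dien-4-ynoate | COC(=O)/C=C(/C)C#C/C=C(\C)CC[C@@H]1[C@@]2(C)CCC[C@@](C)(CO)[C@@H]2[C@@H](O)C[C@@]1(C)O
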